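**Retrosynthetic overview**
1. Target ⇐ face-selective hydroboration–oxidation of a cycloocta-1,3-diene (installs the carbinol and the neighbouring ring-fusion hydrogen) ⇐ dienyl triflate ⇐ 5-8-6-6 β,γ-enone.
2. Eight-membered ring ⇐ four-carbon radical ring expansion of a fused cyclobutanone: a tertiary decalin radical adds to the C=O, the four-membered ring opens and PhS• leaves, giving the ketone, the quaternary methyl centre and the tetrasubstituted alkene in one step.
3. Cyclobutanone and cyclopentane ⇐ [2+2] of a decalin-tethered methyl(alkyl)ketene with (S)-3-methyl-1-(phenylsulfanyl)cyclopentene (from cyclopentenone).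
4. Decalin acid ⇐ reductive alkylation and methyl addition on the (S)-Robinson enone made from 2,5,5-trimethylcyclohexanone and methyl vinyl ketone.
5. Ring order: D (from 3-methylcyclohexenone) → C → A plus a temporary four-membered ring → B.

Labels used below (not IUPAC): ring A C1(sp2)–C2–C3–C4(Me)–C5; ring B C1–C5–C6(OH)–C7(Me)–C8–C9–C10–C11(Me)=C1; ring C C7–C12–C13–C14(Me)–C15–C8; ring D C14–C16–C17–C18(Me2)–C19–C15; α is the face opposite the C14 methyl; decalin intermediates carry naphthalene locants in their names.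

**Step 1**
Reactants: 1 3-methylcyclohex-2-en-1-one
Product: 3 3,6-dimethylcyclohex-2-en-1-one (racemic), via lithium dienolate 2 (not isolated)
Conditions: LDA (1.05 equiv), THF, −78 °C; MeI, −78 → 0 °C
Reagents that add atoms: iodomethane (CI)
Why: Kinetic α′-deprotonation gives the cross-conjugated dienolate, which is C-methylated (enolate alkylation); the new centre is racemic and is equilibrated through the enamine in step 3.

**Step 2**
Reactants: 3 3,6-dimethylcyclohex-2-en-1-one
Product: 4 2,5,5-trimethylcyclohexan-1-one (racemic)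
Conditions: MeMgBr (1.3 equiv), CuI (10 mol %), THF, −20 → 0 °C; aq NH4Cl
Reagents that add atoms: methylmagnesium bromide (C[Mg]Br)
Why: Copper-catalysed conjugate addition (Kharasch type) to the β-methyl enone creates the gem-dimethyl carbon; no lasting stereocentre is formed.

**Step 3**
Reactants: 4 2,5,5-trimethylcyclohexan-1-one; 5 but-3-en-2-one
Product: 9 (S)-4a,7,7-trimethyl-4,4a,5,6,7,8-hexahydronaphthalen-2(3H)-one, via imine 6 (not isolated), via Michael-adduct imine 7 (not isolated), via diketone 8 (not isolated)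
Conditions: (R)-1-phenylethylamine (1.05 equiv), TsOH (cat.), PhMe, reflux (Dean–Stark); 5, THF, 40 °C; 10% aq AcOH, rt; then NaOMe (0.2 equiv), MeOH, 60 °C (telescoped, amine recovered)
Reagents that add atoms: none
Why: d'Angelo deracemising Michael addition of the more substituted secondary enamine (aza-ene-like transition state, enone anti to phenyl) sets quaternary C14 as S with the (R)-amine (the (S)-amine gives the R series with 2-methylcyclohexanone), and aldol condensation completes the Robinson annulation.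

**Step 4**
Reactants: 10 3-methyloxolan-2-one (racemic)
Product: 12 methyl 4-iodo-2-methylbutanoate (racemic), via silyl ester 11 (not isolated)
Conditions: TMSI (1.2 equiv), CH2Cl2, rt; then MeOH, 40 °C
Reagents that add atoms: iodotrimethylsilane (C[Si](C)(C)I); methanol (CO)
Why: SN2 opening of the O-silylated lactone by iodide at the primary carbon (Olah-type lactone cleavage) and acid-catalysed esterification; the α-centre is racemic and is destroyed in step 9.

**Step 5**
Reactants: 9 (S)-4a,7,7-trimethyl-4,4a,5,6,7,8-hexahydronaphthalen-2(3H)-one; 12 methyl 4-iodo-2-methylbutanoate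
Product: 14 methyl 2-methyl-4-[(1S,4aS,8aS)-4a,7,7-trimethyl-2-oxodecahydronaphthalen-1-yl]butanoate (2-epimers), via lithium enolate 13 (not isolated)
Conditions: Li (2.2 equiv), t-BuOH (1.0 equiv), NH3(l)/THF, −78 °C; isoprene; 12 (2 equiv), −78 → −33 °C; NH4Cl
Reagents that add atoms: none
Why: Stork reductive alkylation (Birch-type enone reduction): axial protonation at C15 gives the trans C/D fusion, and the regiospecific enolate is alkylated at C8 from the α-face (anti to the angular methyl), giving the equatorial side chain, which is also the thermodynamic epimer next to the ketone.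

**Step 6**
Reactants: 14 methyl 2-methyl-4-[(1S,4aS,8aS)-4a,7,7-trimethyl-2-oxodecahydronaphthalen-1-yl]butanoate
Product: 16 4-[(1S,4aS,8aS)-2-hydroxy-2,4a,7,7-tetramethyldecahydronaphthalen-1-yl]-2-methylbutanoic acid (epimers at the carbinol and at C2 of the acid), via hydroxy ester 15 (not isolated)
Conditions: MeMgBr (1.2 equiv), THF, −78 → −20 °C; then LiOH, H2O/MeOH, 50 °C; 1 M HCl to pH 3
Reagents that add atoms: methylmagnesium bromide (C[Mg]Br); lithium hydroxide ([Li+].[OH-])
Why: Chemoselective Grignard addition to the ketone beside the α-branched ester, then saponification; the carbinol configuration is irrelevant because C7 becomes a radical in step 10.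

**Step 7**
Reactants: 17 cyclopent-2-en-1-one
Product: 19 (S)-3-methylcyclopent-1-en-1-yl trifluoromethanesulfonate, via zinc enolate 18 (not isolated)
Conditions: Me2Zn (1.5 equiv), (CuOTf)2·C6H6 (1 mol %), chiral peptide-based phosphine ligand (2.4 mol %), PhMe, −30 °C; then Tf2O (1.5 equiv), −78 → 0 °C
Reagents that add atoms: dimethylzinc (C[Zn]C); trifluoromethanesulfonic anhydride (O=S(=O)(OS(=O)(=O)C(F)(F)F)C(F)(F)F)
Why: Copper-catalysed asymmetric conjugate addition (ligand enantiomer chosen for the S product) sets C4, and O-triflation of the regiodefined zinc enolate fixes the double bond on the methyl side.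

**Step 8**
Reactants: 19 (S)-3-methylcyclopent-1-en-1-yl trifluoromethanesulfonate
Product: 20 (S)-3-methyl-1-(phenylsulfanyl)cyclopent-1-ene
Conditions: PhSH (1.1 equiv), Pd2(dba)3 (2.5 mol %), Xantphos (5 mol %), iPr2NEt (2 equiv), 1,4-dioxane, 90 °C
Reagents that add atoms: benzenethiol (Sc1ccccc1)
Why: Palladium-catalysed C–S cross-coupling (Migita type) of the alkenyl triflate keeps the alkene position and does not touch the stereocentre.

**Step 9**
Reactants: 16 4-[(1S,4aS,8aS)-2-hydroxy-2,4a,7,7-tetramethyldecahydronaphthalen-1-yl]-2-methylbutanoic acid; 20 (S)-3-methyl-1-(phenylsulfanyl)cyclopent-1-ene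
Product: 23 (4S)-7-{2-[(1S,4aS,8aS)-2-hydroxy-2,4a,7,7-tetramethyldecahydronaphthalen-1-yl]ethyl}-4,7-dimethyl-1-(phenylsulfanyl)bicyclo[3.2.0]heptan-6-one (diastereomer mixture), via mixed anhydride 21 (not isolated), via ketene 22 (not isolated)
Conditions: TsCl (1.3 equiv), Et3N (3 equiv), 20 (3 equiv, excess recovered), PhMe, 90 °C, slow addition of 16
Reagents that add atoms: none
Why: The mixed sulfonic anhydride loses tosylate to give the methyl(alkyl)ketene, which undergoes thermal ketene–alkene [2+2] cycloaddition with the electron-rich vinyl sulfide (nucleophilic C5 bonds to the ketene carbonyl carbon C6, sulfur-bearing C1 to C11) to give the cis-fused 3-sulfanylcyclobutanone; the new centres C1, C5 and C11 need no control because all become sp2 or are reset in steps 10–13.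

**Step 10**
Reactants: 23 (4S)-7-{2-[(1S,4aS,8aS)-2-hydroxy-2,4a,7,7-tetramethyldecahydronaphthalen-1-yl]ethyl}-4,7-dimethyl-1-(phenylsulfanyl)bicyclo[3.2.0]heptan-6-one
Product: 25 (1(11)Z,4S,7S,8S,14S,15S)-tetracyclic β,γ-enone with the ketone at C6 (C5 epimers), via benzoxazoline adduct 24 (not isolated)
Conditions: 5,7-di-tert-butyl-3-phenylbenzoxazolium BF4 (1.5 equiv), pyridine (1.5 equiv), MTBE, rt; then [Ir(ppy)2(dtbbpy)]PF6 (2 mol %), quinuclidine (1.5 equiv), DMA, 450 nm LEDs, rt, 5 mM; crude product used at once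
Reagents that add atoms: none
Why: Proposed new method: the NHC adduct of the tertiary carbinol is oxidised by the excited Ir(III) catalyst and, after proton loss, fragments to the C7 tertiary radical, which adds 6-exo to the strained cyclobutanone carbonyl C6 through a chair transition state that makes the new C6–C7 bond equatorial on ring C (methyl axial, α; the alternative puts the fully substituted C6 axial against two syn-axial hydrogens), the cyclobutyloxy radical opens by β-scission of C6–C11 (strain release, tertiary radical) and the C11 radical expels PhS• from C1 to give the Z C1=C11 alkene, PhS• being reduced by Ir(II) so the cycle is redox-neutral; the closest known reactions are the Dowd–Beckwith ring expansion of 2-(ω-haloalkyl)cyclobutanones under Bu3SnH and photoredox deoxygenative radical generation from NHC–alcohol adducts, neither shown with a tertiary radical adding to a ketone of this kind or with a β-sulfanyl terminating group.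

**Step 11**
Reactants: 25 (1(11)Z,4S,7S,8S,14S,15S)-tetracyclic β,γ-enone
Product: 27 dienyl triflate (C6–OTf; C5=C6 and C1=C11), via potassium dienolate 26 (not isolated)
Conditions: KHMDS (1.2 equiv), THF, −78 °C; PhNTf2 (1.3 equiv), −78 → 0 °C
Reagents that add atoms: N-phenylbis(trifluoromethanesulfonimide) (O=S(=O)(N(c1ccccc1)S(=O)(=O)C(F)(F)F)C(F)(F)F)
Why: C5 is the only enolisable position (C7 is quaternary) and is doubly activated, so the linear dienolate forms and is O-triflated (enol triflate formation); this deliberately erases the C5 configuration.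

**Step 12**
Reactants: 27 dienyl triflate
Product: 28 (1(11)Z,5Z,4S,7S,8S,14S,15S)-ring-B 1,3-diene
Conditions: Pd(OAc)2 (5 mol %), PPh3 (10 mol %), HCO2H (2 equiv), Bu3N (3 equiv), DMF, 60 °C
Reagents that add atoms: none
Why: Palladium-catalysed formate reduction of the alkenyl triflate (Cacchi reduction) replaces OTf by H without touching the alkenes or stereocentres.

**Step 13**
Reactants: 28 (1(11)Z,5Z,4S,7S,8S,14S,15S)-ring-B 1,3-diene
Product: 30 target (1(11)Z,4S,5S,6R,7S,8S,14S,15S)-alcohol, via alkylborane 29 (not isolated)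
Conditions: BH3·THF (1.5 equiv), THF, 0 °C → rt; then 3 M NaOH, 30% H2O2, 0 °C → rt
Reagents that add atoms: hydrogen peroxide (OO)
Why: Hydroboration–oxidation (Brown): borane adds anti-Markovnikov and syn across the trisubstituted C5=C6 bond (boron at C6; the tetrasubstituted C1=C11 bond is inert) from the diene face opposite the C4 methyl and the pseudo-axial C7 methyl, and oxidation with retention gives the 5S,6R centres.

**Compound list**
1 | 3-methylcyclohex-2-en-1-one | CC1=CC(=O)CCC1 | starting material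
2 | lithium 5-methylcyclohexa-1,5-dien-1-olate | [Li+].CC1=CC([O-])=CCC1 | intermediate
3 | 3,6-dimethylcyclohex-2-en-1-one (racemic) | CC1=CC(=O)C(C)CC1 | intermediate
4 | 2,5,5-trimethylcyclohexan-1-one (racemic) | CC1CCC(C)(C)CC1=O | intermediate
5 | but-3-en-2-one | CC(=O)C=C | starting material
6 | N-[(R)-1-phenylethyl]imine of 4 | CC1CCC(C)(C)CC1=N[C@H](C)c1ccccc1 | intermediate
7 | N-[(R)-1-phenylethyl]imine of 8 (Michael adduct) | CC(=O)CC[C@]1(C)CCC(C)(C)CC1=N[C@H](C)c1ccccc1 | intermediate
8 | (S)-2,5,5-trimethyl-2-(3-oxobutyl)cyclohexan-1-one | CC(=O)CC[C@]1(C)CCC(C)(C)CC1=O | intermediate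
9 | (S)-4a,7,7-trimethyl-4,4a,5,6,7,8-hexahydronaphthalen-2(3H)-one | O=C1C=C2CC(C)(C)CC[C@@]2(C)CC1 | intermediate
10 | 3-methyloxolan-2-one (racemic) | CC1CCOC1=O | starting material
11 | trimethylsilyl 4-iodo-2-methylbutanoate | CC(CCI)C(=O)O[Si](C)(C)C | intermediate
12 | methyl 4-iodo-2-methylbutanoate (racemic) | COC(=O)C(C)CCI | intermediate
13 | lithium (4aS,8aS)-4a,7,7-trimethyl-3,4,4a,5,6,7,8,8a-octahydronaphthalen-2-olate (trans-fused) | [Li+].[O-]C1=C[C@@H]2CC(C)(C)CC[C@@]2(C)CC1 | intermediate
14 | methyl 2-methyl-4-[(1S,4aS,8aS)-4a,7,7-trimethyl-2-oxodecahydronaphthalen-1-yl]butanoate (2-epimers) | O=C1CC[C@]2(C)CCC(C)(C)C[C@H]2[C@@H]1CCC(C)C(=O)OC | intermediate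
15 | methyl 4-[(1S,4aS,8aS)-2-hydroxy-2,4a,7,7-tetramethyldecahydronaphthalen-1-yl]-2-methylbutanoate (epimers at carbinol and C2) | CC1(O)CC[C@]2(C)CCC(C)(C)C[C@H]2[C@@H]1CCC(C)C(=O)OC | intermediate
16 | 4-[(1S,4aS,8aS)-2-hydroxy-2,4a,7,7-tetramethyldecahydronaphthalen-1-yl]-2-methylbutanoic acid (epimers at carbinol and C2) | CC1(O)CC[C@]2(C)CCC(C)(C)C[C@H]2[C@@H]1CCC(C)C(=O)O | intermediate
17 | cyclopent-2-en-1-one | O=C1C=CCC1 | starting material
18 | methylzinc (S)-3-methylcyclopent-1-en-1-olate | C[C@H]1CCC(O[Zn]C)=C1 | intermediate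
19 | (S)-3-methylcyclopent-1-en-1-yl trifluoromethanesulfonate | C[C@H]1CCC(OS(=O)(=O)C(F)(F)F)=C1 | intermediate
20 | (S)-3-methyl-1-(phenylsulfanyl)cyclopent-1-ene | C[C@H]1CCC(Sc2ccccc2)=C1 | intermediate
21 | mixed anhydride of 16 with 4-methylbenzenesulfonic acid | CC1(O)CC[C@]2(C)CCC(C)(C)C[C@H]2[C@@H]1CCC(C)C(=O)OS(=O)(=O)c1ccc(C)cc1 | intermediate
22 | 4-[(1S,4aS,8aS)-2-hydroxy-2,4a,7,7-tetramethyldecahydronaphthalen-1-yl]-2-methylbut-1-en-1-one (ketene) | CC1(O)CC[C@]2(C)CCC(C)(C)C[C@H]2[C@@H]1CCC(C)=C=O | intermediate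
23 | (4S)-7-{2-[(1S,4aS,8aS)-2-hydroxy-2,4a,7,7-tetramethyldecahydronaphthalen-1-yl]ethyl}-4,7-dimethyl-1-(phenylsulfanyl)bicyclo[3.2.0]heptan-6-one (cis-fused; bridgeheads, C7 of the bicycle and carbinol not controlled) | CC1(O)CC[C@]2(C)CCC(C)(C)C[C@H]2[C@@H]1CCC1(C)C(=O)C2[C@@H](C)CCC12Sc1ccccc1 | intermediate
24 | 2-alkoxy-5,7-di-tert-butyl-3-phenyl-2,3-dihydro-1,3-benzoxazole formed at the carbinol of 23 | CC1(OC3Oc4c(C(C)(C)C)cc(C(C)(C)C)cc4N3c3ccccc3)CC[C@]2(C)CCC(C)(C)C[C@H]2[C@@H]1CCC1(C)C(=O)C2[C@@H](C)CCC12Sc1ccccc1 | intermediate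
25 | (1(11)Z,4S,7S,8S,14S,15S)-5-8-6-6 β,γ-enone: C6 ketone, C1=C11 alkene, C7 methyl α (axial), B/C/D trans-anti-trans, C5 epimers | C/C1=C2\CC[C@H](C)C2C(=O)[C@@]2(C)CC[C@]3(C)CCC(C)(C)C[C@H]3[C@@H]2CC1 | intermediate
26 | potassium dienolate of 25 (O–C6=C5–C1=C11) | [K+].C/C1=C2\CC[C@H](C)/C2=C(\[O-])[C@@]2(C)CC[C@]3(C)CCC(C)(C)C[C@H]3[C@@H]2CC1 | intermediate
27 | dienyl triflate (C6–OTf; C5=C6 and C1=C11; 4S,7S,8S,14S,15S) | C/C1=C2\CC[C@H](C)/C2=C(\OS(=O)(=O)C(F)(F)F)[C@@]2(C)CC[C@]3(C)CCC(C)(C)C[C@H]3[C@@H]2CC1 | intermediate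
28 | (1(11)Z,5Z,4S,7S,8S,14S,15S)-diene (C5=C6–H and C1=C11 in ring B) | C/C1=C2\CC[C@H](C)/C2=C/[C@@]2(C)CC[C@]3(C)CCC(C)(C)C[C@H]3[C@@H]2CC1 | intermediate
29 | C6 alkylborane (C5–H and C6–BH2 syn, on the face opposite the C4 and C7 methyls) | C/C1=C2\CC[C@H](C)[C@@H]2[C@@H](B)[C@@]2(C)CC[C@]3(C)CCC(C)(C)C[C@H]3[C@@H]2CC1 | intermediate
30 | (1(11)Z,4S,5S,6R,7S,8S,14S,15S)-alcohol CNP0399382.1 | C/C1=C2\CC[C@H](C)[C@@H]2[C@@H](O)[C@@]2(C)CC[C@]3(C)CCC(C)(C)C[C@H]3[C@@H]2CC1 | target

**Step count**
Total: 13 steps. Longest linear sequence: 10 steps (1, 2, 3, 5, 6, 9, 10, 11, 12, 13).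

**Three steps most likely to fail**

Step 10 (the proposed ring expansion). The tertiary radical may be reduced before it adds to the hindered carbonyl, the four-membered ring may open toward C5 instead of C11, or the amine base may move the alkene into conjugation. The fallback sets out from 23 and comes back at 25. HCl gas (CH2Cl2, 0 °C) turns the carbinol into the tertiary chloride F5. Bu3SnH (syringe pump) with AIBN in benzene at 80 °C, the established tin hydride Dowd–Beckwith protocol with a halide radical precursor, then gives 25 by the same addition, β-scission and thiyl loss, run as a stoichiometric chain without photocatalyst or base.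

Step 9 (ketene [2+2]). The cycloaddition joins two fully substituted carbons, and the free tertiary alcohol may be acylated by the ketene. The fallback sets out from 16 and comes back at 23. Coupling with dimethylamine (EDC, HOBt) gives the dimethylamide F3, and TMSCl/imidazole gives the silyl ether amide F4. Tf2O and 2,4,6-collidine with 20 in 1,2-dichloroethane at 60 °C generate the far more electrophilic keteniminium salt (Ghosez cycloaddition). Aqueous NaHCO3 and then dilute HCl/THF hydrolyse the cyclobutaniminium salt and the silyl ether to 23.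

Step 5 (reductive alkylation with an unactivated iodide). Proton transfer and over-alkylation can lower the yield. The fallback sets out from 9 and comes back at 14. Li/NH3 followed by allyl bromide gives the allyl ketone F1. Cross-metathesis with methyl methacrylate (Hoveyda–Grubbs II, CH2Cl2, 40 °C) gives the enoate F2. Hydrogenation (H2, Pd/C, EtOAc) gives 14.

**Further compounds**
F1 | step 5 | (1S,4aS,8aS)-1-allyl-4a,7,7-trimethyloctahydronaphthalen-2(1H)-one (allyl ketone) | O=C1CC[C@]2(C)CCC(C)(C)C[C@H]2[C@@H]1CC=C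
F2 | step 5 | methyl (E)-2-methyl-4-[(1S,4aS,8aS)-4a,7,7-trimethyl-2-oxodecahydronaphthalen-1-yl]but-2-enoate (enoate) | O=C1CC[C@]2(C)CCC(C)(C)C[C@H]2[C@@H]1C/C=C(\C)C(=O)OC
F3 | step 9 | 4-[(1S,4aS,8aS)-2-hydroxy-2,4a,7,7-tetramethyldecahydronaphthalen-1-yl]-N,N,2-trimethylbutanamide (dimethylamide) | CC1(O)CC[C@]2(C)CCC(C)(C)C[C@H]2[C@@H]1CCC(C)C(=O)N(C)C
F4 | step 9 | O-trimethylsilyl ether of F3 (silyl ether amide) | CC1(O[Si](C)(C)C)CC[C@]2(C)CCC(C)(C)C[C@H]2[C@@H]1CCC(C)C(=O)N(C)C
F5 | step 10 | tertiary chloride of 23 (Cl in place of the C7 hydroxyl) | CC1(Cl)CC[C@]2(C)CCC(C)(C)C[C@H]2[C@@H]1CCC1(C)C(=O)C2[C@@H](C)CCC12Sc1ccccc1
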